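## Analysis of the target

Target 25 is a daucane-type sesquiterpenoid diester on a cis-fused hydroazulene. Ring A is the cyclopentane C1–C2–C3–C4–C5 and ring B the cycloheptene C1–C5–C6–C7–C8–C9–C10. C1 is the quaternary methyl-bearing fusion carbon, C4 the isopropyl carbinol, C5 the fusion CH, C6 the aroyloxy carbon, C8=C9 the trisubstituted alkene (methyl on C8) and C10 the tigloyloxy carbon. The five stereocentres are (1R,4R,5S,6R,10R). Calling β the face of ring B that carries the C1–C2 and C5–C4 bonds, the C1 methyl, C5–H, the C4 isopropyl group and the C10 oxygen are α, while the C4 hydroxyl and the C6 oxygen are β. The sensitive groups are the allylic, neopentylic tiglate at C10, the 4-hydroxybenzoate at C6 (which can migrate to the syn tertiary hydroxyl under base), the free phenol and the tertiary alcohol. The difficulty lies in the quaternary C1 flanked by two stereocentres, the seven-membered ring, and two secondary oxygens that must be told apart and placed on opposite faces. The strategy rests on the 1,4-relationship of C6 and C10 across the C1–C5 bond: C6, C10, the bond C5–C1 and the chain C7–C8–C9 are the atoms of an 8-oxabicyclo[3.2.1]octane with C6 and C10 as bridgeheads. That is the product of a (5+2) cycloaddition of a 4-methyl-3-oxidopyrylium across the C1=C5 bond of a cyclopentenone. Because the two C–O bonds are trans on ring B, one bridging oxygen cannot serve both carbinols; it is kept at C6 and the C10 oxygen is put back from the other face.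

## Retrosynthetic reasoning

Compound numbers are those of the steps below.

**Silyl groups (25 ⇐ 24).** The phenol and the C4 hydroxyl are unmasked together at the end. This keeps the phenol out of every acylation and base step and keeps a C4 alkoxide away from the syn C6 ester.

**Alkene (24 ⇐ 21 ⇐ 20).** The C8=C9 alkene with its C7 methylene is traced back to a C9 ketone conjugated with C7=C8. A C9 carbonyl lets the alkene be placed without regiochemical choice, because hydrogen is delivered to C7 inside the allylic diazene 23. It is also the carbonyl the cycloaddition leaves behind and the one needed to oxygenate C10.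

**C10 ester and C10 oxygen (20 ⇐ 17 + 18; 17 ⇐ 15).** The acyl–O bond is cut first, then the C10–O bond, back to the C10 methylene of 15. Forward, oxidation of the C9–C10 enolate 16 must deliver oxygen to the α face, trans to the C6 oxygen. C10 is the only α′ position of the enone, so there is no regiochemical competition on carbon.

**C6 ester (15 ⇐ 11 + 14; 14 ⇐ 12).** The C6 alcohol is the only free hydroxyl of 11. The two esters are therefore distinguished by the order in which their hydroxyls appear, not by extra protecting groups.

**Oxygen bridge (11 ⇐ 10).** In the reverse sense the C6 oxygen is joined to C10. Forward, the C10–O bond α to the C9 ketone is cleaved reductively. The cut is made at C10 and not at C6 because C6 already has the right configuration and C10 the wrong one, and because C10 can be re-oxygenated through the ketone while C6 could not.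

**Isopropyl group (10 ⇐ 9 ⇐ 8).** The C4–isopropyl bond is cut back to the C4 ketone of 8. The addition is done on the rigid tricycle, where ring A shows one open face, and before the bridge is opened. The second carbonyl (C9) is conjugated, hindered and cannot enolise.

**Key disconnection (8 ⇐ 4 + 5, through 6 and 7).** Bonds C1–C10 and C5–C6 are cut. They are the only ring B bonds that join ring A to the two oxygenated carbons. Cutting them removes the quaternary centre, the ring fusion and the C6 carbinol in one operation and leaves two small pieces: 7 carries C6–C10 with the C8 methyl and both oxygen sites, and 5 carries ring A with the C1 methyl and the C4 carbonyl. The forward reaction must bond the ylide carbon next to the oxido group to the methyl-bearing β-carbon, approach exo, and use one face of 5.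

**Ylide precursor (4 ⇐ 3 ⇐ 2 ⇐ 1).** The acetal C–O bond is cut, then the oxidative ring expansion of a furylmethanol is reversed, then the reduction of the acid. These are three reliable steps, so the risk of the route sits in the cycloaddition.

## Alternatives that were turned down

**Alternative 1:** Divinylcyclopropane rearrangement.
- **Disconnection:** the C7–C8 bond of ring B, back to a bicyclo[3.1.0]hexane in which C5–C10 is a cyclopropane bond.
- **Forward key step:** heating the cis-divinylcyclopropane A2 (siloxyvinyl on C5, (E)-propenyl on C10) gives the hydroazulene silyl enol ether A1 by Cope rearrangement.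
- **For:** the rearrangement is strain-driven, stereospecific and known chemistry, which is more than can be said for the key step chosen here. A1 has C6 at the ketone level, the C4 carbinol in place and an alkene next to C10.
- **Against:** A2 has two adjacent fully substituted cyclopropane carbons (C1, C5) beside the tertiary silyloxy carbon C4, so the real risk moves into a long precursor synthesis. C5 is sp2 in A1, and the cis fusion must be reset by protonation. The C8 stereocentre is made only to be destroyed. C6 still needs a face-selective reduction, and C10 an oxygen together with an alkene shift.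
- **Comparison:** the chosen route reaches its cycloaddition partners in three steps and sets C1, C5 and the C6 oxygen together, at the price of an unprecedented catalysis.

**Alternative 2:** Semipinacol contraction–expansion.
- **Disconnection:** the C1–C5 bond, by a retro-1,2-shift to a decalin in which C1 is bonded to C6.
- **Forward key step:** an alkoxide base converts the trans-decalin hydroxy mesylate A4 (axial C6 hydroxyl, equatorial C5 mesylate anti to the C6–C1 bond), made from the (R)-Wieland–Miescher ketone A5, into the hydroazulen-6-one A3.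
- **For:** on precedent and on certainty of absolute configuration this is the strongest of the four. Every step is known, and the quaternary C1 comes enantiopure from A5.
- **Against:** A3 lacks the C8 methyl, the alkene and the isopropyl group. C8 is β to both ring B carbonyls and is reachable only through an enone and conjugate-addition detour. C4 must be oxidised and alkylated late among other carbonyls. The step count is roughly double.
- **Comparison:** the chosen route gives up that reliability for a sequence in which the C8 methyl and both oxygen sites arrive inside the ylide.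

**Alternative 3:** Open-chain oxyallyl (4+3).
- **Disconnection:** C1–C5 and C7–C8, opening both rings to the acyclic chloromethyl ketone A7 with an (E,E)-diene.
- **Forward key step:** an amine base in a fluorinated alcohol ionises A7 to the C5–C6–C7 oxyallyl cation, which adds across the tethered diene to give A6.
- **For:** it is the most convergent ring construction, and A6 already holds every carbon, including the isopropyl group. On atom mapping it is stronger than the chosen route, which has to cleave and re-make a C–O bond.
- **Against:** absolute and relative control must be relayed from one acyclic tertiary carbinol (C4), itself hard to make enantioenriched, through a forming five-membered ring to a quaternary diene terminus. A7 needs a linear synthesis of eight to ten steps. The C6 reduction, the C10 oxygenation and the alkene shift remain.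
- **Comparison:** the chosen route offers a three-step precursor, a C6 oxygen fixed relative to the ring fusion by the bridge, and control by a catalyst instead of by a remote stereocentre.

Key step: step 4

Assumption: the oxazaborolidine enantiomer meant in step 4 is the one that leaves the Re face of C2 and C3 of enone 5 open.

## Route

Step 1
Reactants: 1 3-methyl-2-furoic acid
Product: 2 (3-methylfuran-2-yl)methanol
Conditions: LiAlH4, THF, 0 °C to rt; aqueous NaOH work-up
Reagents that add atoms: none
Why: Hydride reduction of the carboxylic acid to the primary alcohol; the furan is inert to LiAlH4 and no stereocentre is involved.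

Step 2
Reactants: 2 (3-methylfuran-2-yl)methanol
Product: 3 6-hydroxy-4-methyl-2H-pyran-3(6H)-one (racemic lactol)
Conditions: mCPBA, CH2Cl2, 0 °C
Reagents that add atoms: 3-chloroperoxybenzoic acid, OOC(=O)c1cccc(Cl)c1
Why: Achmatowicz rearrangement: oxidation of the furan, opening to the ene-dione and closure of the primary hydroxyl onto the aldehyde give the pyranone, the furan 3-methyl becoming the 4-methyl group. The lactol carbon is racemic and stops being a stereocentre in step 4.

Step 3
Reactants: 3 6-hydroxy-4-methyl-2H-pyran-3(6H)-one
Product: 4 6-acetoxy-4-methyl-2H-pyran-3(6H)-one (racemic acetal)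
Conditions: Ac2O, pyridine, DMAP (cat.), CH2Cl2, 0 °C
Reagents that add atoms: acetic anhydride, CC(=O)OC(C)=O
Why: Acylation of the lactol hydroxyl with a weak base in the cold, so that the acetate is not yet eliminated to the ylide.

Step 4
Reactants: 4 6-acetoxy-4-methyl-2H-pyran-3(6H)-one; 5 3-methylcyclopent-2-en-1-one
Product: 8 oxygen-bridged tricyclic enone-dione (1R,5S,6R,10R; C4 and C9 ketones; C7=C8 alkene; 6,10-oxygen bridge), via oxocarbenium triflate 6 (not isolated), via oxidopyrylium ylide 7 (not isolated)
Conditions: 5 (3 equiv), B-(o-tolyl)oxazaborolidine·AlBr3 from diphenylprolinol (20 mol %, in the antipode that leads to (1R,5S,6R,10R)-8), 2,6-di-tert-butyl-4-methylpyridine, CH2Cl2, −40 °C; TMSOTf added slowly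
Reagents that add atoms: none
Why: Proposed new method: TMSOTf removes the anomeric acetate of 4 as TMSOAc, the hindered pyridine takes a proton from the CH2 group of cation 6, and the 3-oxidopyrylium 7 adds as a carbonyl ylide across the C1=C5 bond of enone 5 bound through its carbonyl oxygen to the cationic boron of the catalyst; the closest known reaction type is the thermal, amine-promoted (5+2) cycloaddition of 3-oxidopyrylium ylides with cyclic enones, which gives racemic adducts, and the enone activation is borrowed from cycloadditions of cyclic enones catalysed by AlBr3-activated oxazaborolidines. A trialkylamine and free acetate, the usual way to the ylide, would titrate this Lewis acid, hence the silyl transfer and a pyridine too hindered to bind boron or aluminium. The seven-membered carbocycle (C1, C5, C6, C7, C8, C9, C10) closes intermolecularly by suprafacial union of the five ylide atoms with the alkene, both ring bonds forming in this step and C10–C1 running ahead of C6–C5; the oxygen bridge and ring A are already present in the partners. Regiochemistry is set by polarity: the ylide carbon next to the oxido group, the nucleophilic terminus, bonds to the β-carbon C1, whose electrophilicity the Lewis acid raises. C1 and C5 come out cis because the alkene is attacked on one face, C6 and C10 are tied to each other by the bridge, and the C5/C6 relationship comes from exo approach, expected because the endo mode forces the catalyst-bound cyclopentenone under the methyl-bearing carbon chain of the ylide. The absolute configuration is set by the catalyst, which sits on the carbonyl lone pair syn to C5–H and shields one enone face with an aryl group, its enantiomer being chosen so that the ylide must take the Re face of both alkene carbons. Excess 5 and slow release of 7 are meant to hold back ylide dimerisation.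

Step 5
Reactants: 8 oxygen-bridged tricyclic enone-dione
Product: 9 (1R,4R,5S,6R,10R)-6,10-epoxy-4-hydroxydauc-7-en-9-one (C4 isopropyl carbinol of 8)
Conditions: iPrMgCl, CeCl3, THF, −78 °C
Reagents that add atoms: isopropylmagnesium chloride, CC(C)[Mg]Cl
Why: Carbonyl addition of the organocerium reagent, which is nucleophilic but weakly basic, so enolisation of C4 and β-elimination of the C6–O bridge bond are held back; the saturated cyclopentanone reacts ahead of the conjugated, α-methylated C9 ketone. The reagent reaches C4 from the α face of ring A, which carries only C5–H and the C1 methyl, because the β face looks onto the oxygen bridge; isopropyl therefore ends cis to C5–H and the hydroxyl syn to the C6 oxygen (4R).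

Step 6
Reactants: 9 (1R,4R,5S,6R,10R)-6,10-epoxy-4-hydroxydauc-7-en-9-one
Product: 10 (1R,4R,5S,6R,10R)-6,10-epoxy-4-(trimethylsilyloxy)dauc-7-en-9-one
Conditions: TMSOTf, 2,6-lutidine, CH2Cl2, −78 to 0 °C
Reagents that add atoms: trimethylsilyl trifluoromethanesulfonate, C[Si](C)(C)OS(=O)(=O)C(F)(F)F
Why: Silylation of the tertiary alcohol; the remaining C9 ketone has only bridgehead neighbours and cannot form a silyl enol ether. The ether prevents a C4 alkoxide in step 10, where it could take the syn C6 aroyl group.

Step 7
Reactants: 10 (1R,4R,5S,6R,10R)-6,10-epoxy-4-(trimethylsilyloxy)dauc-7-en-9-one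
Product: 11 (1S,4R,5S,6R)-6-hydroxy-4-(trimethylsilyloxy)dauc-7-en-9-one
Conditions: SmI2 (2.5 equiv), THF/MeOH, −78 °C
Reagents that add atoms: none
Why: Electron transfer to the C9 ketone gives a ketyl that expels the α oxygen, a second electron gives the C9–C10 dienolate, and methanol protonates C10; this is the standard reductive cleavage of α-alkoxy ketones by SmI2. C6 keeps its oxygen and its configuration, and the C7=C8 enone is restored on protonation.

Step 8
Reactants: 12 4-hydroxybenzoic acid
Product: 14 4-(tert-butyldimethylsilyloxy)benzoic acid, via bis-silyl derivative 13 (not isolated)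
Conditions: TBSCl, imidazole, DMF, rt; then K2CO3, MeOH/THF/H2O, rt; citric acid
Reagents that add atoms: tert-butyldimethylsilyl chloride, CC(C)(C)[Si](C)(C)Cl
Why: Both acidic hydroxyls are silylated and the labile silyl ester is then solvolysed selectively, leaving the aryl silyl ether.

Step 9
Reactants: 11 (1S,4R,5S,6R)-6-hydroxy-4-(trimethylsilyloxy)dauc-7-en-9-one; 14 4-(tert-butyldimethylsilyloxy)benzoic acid
Product: 15 (1S,4R,5S,6R)-6-[4-(tert-butyldimethylsilyloxy)benzoyloxy]-4-(trimethylsilyloxy)dauc-7-en-9-one
Conditions: EDC·HCl, DMAP, CH2Cl2, 0 °C to rt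
Reagents that add atoms: none
Why: Steglich esterification of the only free hydroxyl, the secondary allylic C6 alcohol; the carbinol carbon is not touched, so its configuration from step 4 is kept.

Step 10
Reactants: 15 (1S,4R,5S,6R)-6-[4-(tert-butyldimethylsilyloxy)benzoyloxy]-4-(trimethylsilyloxy)dauc-7-en-9-one
Product: 17 (1R,4R,5S,6R,10S)-6-[4-(tert-butyldimethylsilyloxy)benzoyloxy]-10-hydroxy-4-(trimethylsilyloxy)dauc-7-en-9-one, via sodium dienolate 16 (not isolated)
Conditions: NaN(SiMe3)2, THF, −78 °C; 2-(phenylsulfonyl)-3-phenyloxaziridine, −78 °C; aqueous NH4Cl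
Reagents that add atoms: 2-(phenylsulfonyl)-3-phenyloxaziridine, O=S(=O)(c1ccccc1)N1OC1c1ccccc1
Why: Kinetic deprotonation at C10, the only α′ position, gives the cross-conjugated dienolate 16, and the N-sulfonyloxaziridine transfers oxygen to C10 (enolate hydroxylation; sodium is used so that the product alkoxide does not add to the sulfonimine). The β face of ring B is the concave face of the cis-fused bicycle and carries C2–C3 of ring A, the C4 silyloxy group and the C6 ester, so oxygen should enter from the α face, cis to the C1 methyl and trans to the C6 oxygen (10S).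

Step 11
Reactants: 17 (1R,4R,5S,6R,10S)-6-[4-(tert-butyldimethylsilyloxy)benzoyloxy]-10-hydroxy-4-(trimethylsilyloxy)dauc-7-en-9-one; 18 tiglic acid
Product: 20 (1R,4R,5S,6R,10S)-6-[4-(tert-butyldimethylsilyloxy)benzoyloxy]-10-[(E)-2-methylbut-2-enoyloxy]-4-(trimethylsilyloxy)dauc-7-en-9-one, via mixed anhydride 19 (not isolated)
Conditions: 18, 2,4,6-trichlorobenzoyl chloride, Et3N, toluene, rt; then 17, DMAP, rt
Reagents that add atoms: none
Why: Yamaguchi esterification through mixed anhydride 19, chosen for the hindered neopentylic C10 alcohol; tiglic acid is the stable E isomer, and acylation on oxygen leaves the C10 stereocentre alone.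

Step 12
Reactants: 20 (1R,4R,5S,6R,10S)-6-[4-(tert-butyldimethylsilyloxy)benzoyloxy]-10-[(E)-2-methylbut-2-enoyloxy]-4-(trimethylsilyloxy)dauc-7-en-9-one
Product: 21 C9 p-toluenesulfonylhydrazone of 20
Conditions: TsNHNH2, PPTS (cat.), THF, 4 Å sieves, 50 °C
Reagents that add atoms: 4-methylbenzenesulfonohydrazide, Cc1ccc(cc1)S(=O)(=O)NN
Why: Acid-catalysed condensation at the only ketone; mild acid without base keeps the C10 ester and C10–H in place. Partial loss of the tertiary silyl ether here would be of no consequence, since step 14 removes it.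

Step 13
Reactants: 21 C9 p-toluenesulfonylhydrazone of 20
Product: 24 (1R,4R,5S,6R,10R)-6-[4-(tert-butyldimethylsilyloxy)benzoyloxy]-10-[(E)-2-methylbut-2-enoyloxy]-4-(trimethylsilyloxy)dauc-8-ene, via boryl hydrazine 22 (not isolated), via allylic diazene 23 (not isolated)
Conditions: catecholborane, CHCl3, 0 °C; then NaOAc·3H2O, 60 °C
Reagents that add atoms: none
Why: Catecholborane adds hydride to C=N (22); acetate then triggers loss of p-toluenesulfinate to the allylic diazene 23, whose retro-ene loss of N2 delivers hydrogen to C7 and leaves the alkene at C8=C9. This reductive 1,3-transposition of enone tosylhydrazones is regiospecific, creates no stereocentre and leaves both esters alone.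

Step 14
Reactants: 24 (1R,4R,5S,6R,10R)-6-[4-(tert-butyldimethylsilyloxy)benzoyloxy]-10-[(E)-2-methylbut-2-enoyloxy]-4-(trimethylsilyloxy)dauc-8-ene
Product: 25 (1R,4R,5S,6R,10R)-6-(4-hydroxybenzoyloxy)-10-[(E)-2-methylbut-2-enoyloxy]dauc-8-en-4-ol (target)
Conditions: Bu4NF, AcOH (1:1), THF, 0 °C to rt
Reagents that add atoms: none
Why: Fluoride cleaves the aryl silyl ether and the tertiary trimethylsilyl ether; acetic acid buffers the phenoxide and the C4 alkoxide so that neither ester migrates or is cleaved.

## Compound list

1 | 3-methyl-2-furoic acid | Cc1ccoc1C(=O)O | starting material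
2 | (3-methylfuran-2-yl)methanol | Cc1ccoc1CO | intermediate
3 | 6-hydroxy-4-methyl-2H-pyran-3(6H)-one (racemic) | CC1=CC(O)OCC1=O | intermediate
4 | 6-acetoxy-4-methyl-2H-pyran-3(6H)-one (racemic) | CC(=O)OC1OCC(=O)C(C)=C1 | intermediate
5 | 3-methylcyclopent-2-en-1-one | CC1=CC(=O)CC1 | starting material
6 | 4-methyl-3-oxo-2,3-dihydropyrylium triflate | CC1=CC=[O+]CC1=O.[O-]S(=O)(=O)C(F)(F)F | intermediate (not isolated)
7 | 4-methyl-3-oxidopyrylium | Cc1cc[o+]cc1[O-] | intermediate (not isolated)
8 | oxygen-bridged tricyclic enone-dione: ring A/ring B core with 1-methyl, 8-methyl, C4 and C9 ketones, C7=C8 alkene and an oxygen bridge from C6 to C10 on the β face; (1R,5S,6R,10R) | O1[C@H]2C(=O)C(C)=C[C@@H]1[C@@H]3[C@@]2(C)CCC3=O | intermediate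
9 | (1R,4R,5S,6R,10R)-6,10-epoxy-4-hydroxydauc-7-en-9-one | O1[C@H]2C(=O)C(C)=C[C@@H]1[C@@H]3[C@@]2(C)CC[C@@]3(O)C(C)C | intermediate
10 | (1R,4R,5S,6R,10R)-6,10-epoxy-4-(trimethylsilyloxy)dauc-7-en-9-one | O1[C@H]2C(=O)C(C)=C[C@@H]1[C@@H]3[C@@]2(C)CC[C@@]3(O[Si](C)(C)C)C(C)C | intermediate
11 | (1S,4R,5S,6R)-6-hydroxy-4-(trimethylsilyloxy)dauc-7-en-9-one | C1C(=O)C(C)=C[C@@H](O)[C@@H]2[C@@]1(C)CC[C@@]2(O[Si](C)(C)C)C(C)C | intermediate
12 | 4-hydroxybenzoic acid | O=C(O)c1ccc(O)cc1 | starting material
13 | tert-butyldimethylsilyl 4-(tert-butyldimethylsilyloxy)benzoate | CC(C)(C)[Si](C)(C)OC(=O)c1ccc(O[Si](C)(C)C(C)(C)C)cc1 | intermediate (not isolated)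
14 | 4-(tert-butyldimethylsilyloxy)benzoic acid | CC(C)(C)[Si](C)(C)Oc1ccc(cc1)C(=O)O | intermediate
15 | (1S,4R,5S,6R)-6-[4-(tert-butyldimethylsilyloxy)benzoyloxy]-4-(trimethylsilyloxy)dauc-7-en-9-one | C1C(=O)C(C)=C[C@@H](OC(=O)c3ccc(O[Si](C)(C)C(C)(C)C)cc3)[C@@H]2[C@@]1(C)CC[C@@]2(O[Si](C)(C)C)C(C)C | intermediate
16 | sodium C9–C10 dienolate of 15 | C1=C(O[Na])C(C)=C[C@@H](OC(=O)c3ccc(O[Si](C)(C)C(C)(C)C)cc3)[C@@H]2[C@@]1(C)CC[C@@]2(O[Si](C)(C)C)C(C)C | intermediate (not isolated)
17 | (1R,4R,5S,6R,10S)-6-[4-(tert-butyldimethylsilyloxy)benzoyloxy]-10-hydroxy-4-(trimethylsilyloxy)dauc-7-en-9-one | O[C@@H]1C(=O)C(C)=C[C@@H](OC(=O)c3ccc(O[Si](C)(C)C(C)(C)C)cc3)[C@@H]2[C@@]1(C)CC[C@@]2(O[Si](C)(C)C)C(C)C | intermediate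
18 | tiglic acid, (E)-2-methylbut-2-enoic acid | C/C=C(\C)C(=O)O | starting material
19 | (E)-2-methylbut-2-enoic 2,4,6-trichlorobenzoic anhydride | C/C=C(\C)C(=O)OC(=O)c1c(Cl)cc(Cl)cc1Cl | intermediate (not isolated)
20 | (1R,4R,5S,6R,10S)-6-[4-(tert-butyldimethylsilyloxy)benzoyloxy]-10-[(E)-2-methylbut-2-enoyloxy]-4-(trimethylsilyloxy)dauc-7-en-9-one | C/C=C(\C)C(=O)O[C@@H]1C(=O)C(C)=C[C@@H](OC(=O)c3ccc(O[Si](C)(C)C(C)(C)C)cc3)[C@@H]2[C@@]1(C)CC[C@@]2(O[Si](C)(C)C)C(C)C | intermediate
21 | C9 p-toluenesulfonylhydrazone of 20 (C=N geometry not defined) | C/C=C(\C)C(=O)O[C@@H]1C(=NNS(=O)(=O)c4ccc(C)cc4)C(C)=C[C@@H](OC(=O)c3ccc(O[Si](C)(C)C(C)(C)C)cc3)[C@@H]2[C@@]1(C)CC[C@@]2(O[Si](C)(C)C)C(C)C | intermediate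
22 | N-(1,3,2-benzodioxaborol-2-yl)-N′-tosylhydrazine at C9 (C9 configuration not defined) | C/C=C(\C)C(=O)O[C@@H]1C(N(B5Oc6ccccc6O5)NS(=O)(=O)c4ccc(C)cc4)C(C)=C[C@@H](OC(=O)c3ccc(O[Si](C)(C)C(C)(C)C)cc3)[C@@H]2[C@@]1(C)CC[C@@]2(O[Si](C)(C)C)C(C)C | intermediate (not isolated)
23 | C9 allylic diazene (C9 configuration not defined) | C/C=C(\C)C(=O)O[C@@H]1C(N=N)C(C)=C[C@@H](OC(=O)c3ccc(O[Si](C)(C)C(C)(C)C)cc3)[C@@H]2[C@@]1(C)CC[C@@]2(O[Si](C)(C)C)C(C)C | intermediate (not isolated)
24 | (1R,4R,5S,6R,10R)-6-[4-(tert-butyldimethylsilyloxy)benzoyloxy]-10-[(E)-2-methylbut-2-enoyloxy]-4-(trimethylsilyloxy)dauc-8-ene | C/C=C(\C)C(=O)O[C@@H]1C=C(C)C[C@@H](OC(=O)c3ccc(O[Si](C)(C)C(C)(C)C)cc3)[C@@H]2[C@@]1(C)CC[C@@]2(O[Si](C)(C)C)C(C)C | intermediate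
25 | (1R,4R,5S,6R,10R)-6-(4-hydroxybenzoyloxy)-10-[(E)-2-methylbut-2-enoyloxy]dauc-8-en-4-ol | C/C=C(\C)C(=O)O[C@@H]1C=C(C)C[C@@H](OC(=O)c2ccc(O)cc2)[C@@H]2[C@@]1(C)CC[C@@]2(O)C(C)C | target

## Step count and least certain steps

Total step count: 14. Longest linear sequence: 13 steps (1 to 25 through steps 1–7 and 9–14); step 8 is a one-step side branch.

**Step 4 (key step, proposed new method).**
- **What may go wrong:** dimerisation of the ylide may outrun its addition to the hindered, β,β-disubstituted enone. The Lewis acid may be lost by ligation to the oxido oxygen of the ylide or to the product diketone. Face or exo/endo selectivity may be poor, since no closely related catalytic case exists.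
- **Fallback:** 4 and 5 are combined under the known thermal conditions (Et3N, MeCN with 5 in excess, 60 °C). This should give the racemic exo adduct F1 after chromatographic removal of ylide dimer and any endo isomer. The enantiomers are then separated by preparative chromatography on a chiral stationary phase (amylose tris(3,5-dimethylphenylcarbamate)), the mirror-image adduct F2 is set aside, and the route is rejoined at 8.

**Step 5.**
- **What may go wrong:** the reagent may also add to the C9 enone carbonyl, and its basicity may trigger enolisation at C5 with opening of the β-alkoxy bridge.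
- **Fallback:** setting out from 8, the enone is masked in the flask as its phosphonium silyl enol ether F3 (PPh3, TMSOTf, CH2Cl2). The cerium reagent then meets a single ketone and should give the carbinol F4. Bu4NF in the work-up expels PPh3 and the silyl group and returns 9.

**Step 7.**
- **What may go wrong:** the C6–O bond, vinylogous to the ketone through C7=C8, may cleave in competition with the C10–O bond. The enone may be over-reduced.
- **Fallback:** setting out from 10, thiophenol is added to the enone (PhSH, Et3N cat.) to give the 7-phenylthio ketone F5. C9 is then a saturated ketone with a single activated C–O bond. SmI2 should open the bridge to the hydroxy sulfide F6, and DBU eliminates thiophenol to return the enone 11.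

**Step 10.**
- **What may go wrong:** oxygen may be transferred to the β face, since the C1 methyl sits next to C10 on the α face. Deprotonation may also occur at C6.
- **Fallback:** setting out from 15, if the step gives the 10-epimeric alcohol F7, Swern oxidation gives the C9,C10-dione F8. NaBH4 at −78 °C then reduces the non-conjugated C10 ketone from the same open β face, which now places hydrogen β and oxygen α and returns 17.

**Steps 12 and 13.**
- **What may go wrong:** condensation at the C9 ketone, flanked by the C8 methyl and the acyloxy-bearing C10, may be incomplete. The tiglate may be lost from the α-acyloxy hydrazone.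
- **Fallback:** setting out from 20, Luche reduction (NaBH4, CeCl3·7H2O, MeOH, −78 °C) gives the allylic alcohol F9 (either C9 epimer serves). Mitsunobu displacement with 2-nitrobenzenesulfonylhydrazide (PPh3, diethyl azodicarboxylate, THF, −30 °C) gives the sulfonylhydrazine F10. On warming this loses 2-nitrobenzenesulfinic acid to give diazene 23, which rejoins the route at 24.

## Further compounds

F1 | step 4 | racemic exo adduct (8 and its mirror image, 1:1) | O1[C@H]2C(=O)C(C)=C[C@@H]1[C@@H]3[C@@]2(C)CCC3=O.O1[C@@H]2C(=O)C(C)=C[C@H]1[C@H]3[C@]2(C)CCC3=O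
F2 | step 4 | mirror image of 8, (1S,5R,6S,10S) | O1[C@@H]2C(=O)C(C)=C[C@H]1[C@H]3[C@]2(C)CCC3=O
F3 | step 5 | phosphonium silyl enol ether of 8 (triphenylphosphonio on C7 syn to the bridge, C9 trimethylsilyl enol ether), triflate | O1[C@H]2C(O[Si](C)(C)C)=C(C)[C@@H]([P+](c4ccccc4)(c4ccccc4)c4ccccc4)[C@@H]1[C@@H]3[C@@]2(C)CCC3=O.[O-]S(=O)(=O)C(F)(F)F
F4 | step 5 | C4 isopropyl carbinol of F3, triflate | O1[C@H]2C(O[Si](C)(C)C)=C(C)[C@@H]([P+](c4ccccc4)(c4ccccc4)c4ccccc4)[C@@H]1[C@@H]3[C@@]2(C)CC[C@@]3(O)C(C)C.[O-]S(=O)(=O)C(F)(F)F
F5 | step 7 | 7-phenylthio-7,8-dihydro derivative of 10 (sulfur syn to the bridge, C8 not defined) | O1[C@H]2C(=O)C(C)[C@@H](Sc4ccccc4)[C@@H]1[C@@H]3[C@@]2(C)CC[C@@]3(O[Si](C)(C)C)C(C)C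
F6 | step 7 | 6-hydroxy-7-phenylthio-4-(trimethylsilyloxy)daucan-9-one (C8 not defined) | C1C(=O)C(C)[C@@H](Sc3ccccc3)[C@@H](O)[C@@H]2[C@@]1(C)CC[C@@]2(O[Si](C)(C)C)C(C)C
F7 | step 10 | 10-epimer of 17, (10R)-alcohol | O[C@H]1C(=O)C(C)=C[C@@H](OC(=O)c3ccc(O[Si](C)(C)C(C)(C)C)cc3)[C@@H]2[C@@]1(C)CC[C@@]2(O[Si](C)(C)C)C(C)C
F8 | step 10 | C9,C10-dione from F7 | O=C1C(=O)C(C)=C[C@@H](OC(=O)c3ccc(O[Si](C)(C)C(C)(C)C)cc3)[C@@H]2[C@@]1(C)CC[C@@]2(O[Si](C)(C)C)C(C)C
F9 | step 12 | C9 allylic alcohol from 20 (C9 not defined) | C/C=C(\C)C(=O)O[C@@H]1C(O)C(C)=C[C@@H](OC(=O)c3ccc(O[Si](C)(C)C(C)(C)C)cc3)[C@@H]2[C@@]1(C)CC[C@@]2(O[Si](C)(C)C)C(C)C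
F10 | step 12 | N-(2-nitrobenzenesulfonyl)hydrazine at C9 (C9 not defined) | C/C=C(\C)C(=O)O[C@@H]1C(N(N)S(=O)(=O)c4ccccc4[N+](=O)[O-])C(C)=C[C@@H](OC(=O)c3ccc(O[Si](C)(C)C(C)(C)C)cc3)[C@@H]2[C@@]1(C)CC[C@@]2(O[Si](C)(C)C)C(C)C
A1 | alternative 1 | hydroazulene C6 silyl enol ether with C9=C10 alkene and C8 methyl stereocentre (Cope product) | C1=C[C@@H](C)CC(O[Si](C)(C)C(C)(C)C)=C2[C@@]1(C)CC[C@@]2(O[Si](C)(C)C(C)(C)C)C(C)C
A2 | alternative 1 | cis-divinylcyclopropane: bicyclo[3.1.0]hexane with siloxyvinyl on C5 and (E)-propenyl on C10 | C/C=C/[C@H]1[C@]2(C)CC[C@@](O[Si](C)(C)C(C)(C)C)(C(C)C)[C@]12C(O[Si](C)(C)C(C)(C)C)=C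
A3 | alternative 2 | cis-fused hydroazulen-6-one with C10 dioxolane and C4 silyl ether | C12(OCCO1)CCCC(=O)[C@@H]3[C@@]2(C)CC[C@H]3O[Si](C)(C)C(C)(C)C
A4 | alternative 2 | trans-decalin C6 tertiary alcohol, C5 mesylate, C4 silyl ether, C10 dioxolane | C12(OCCO1)CCC[C@]3(O)[C@@H](OS(C)(=O)=O)[C@H](O[Si](C)(C)C(C)(C)C)CC[C@@]23C
A5 | alternative 2 | (R)-Wieland–Miescher ketone | C[C@@]12CCC(=O)C=C1CCCC2=O
A6 | alternative 3 | cis-fused hydroazulen-6-one with C9=C10 alkene, C8 methyl stereocentre and C4 triethylsilyl ether | C1=C[C@@H](C)CC(=O)[C@@H]2[C@@]1(C)CC[C@@]2(O[Si](CC)(CC)CC)C(C)C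
A7 | alternative 3 | open-chain chloromethyl ketone with (E,E)-diene and C4 triethylsilyl ether | ClCC(=O)C[C@](O[Si](CC)(CC)CC)(C(C)C)CC/C(C)=C/C=C/C
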